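Decide whether the next flask gets more J by counting lifetimes of dissolved monomer.

| setting | violet | flask |
|---|---|---|
| E | 0.092 M | 0.092 M |
| J | 10 mol% | 5 mol% |
| remark | run made earlier |  |
| time |  | 5.0 d |

violet run (percent of the E charged)

| time / h | D / % | E / % |
|---|---|---|
| 2.00 | 4.3 | 89.3 |
| 4.00 | 8.4 | 79.5 |
| 6.00 | 12.3 | 71.8 |
| 8.00 | 15.2 | 64.3 |
| 10.0 | 17.0 | 58.1 |
| 12.0 | 21.3 | 53.4 |

(each reading ± 0.5 percentage points)

- given per volume of solution although it is solid: E
- at the start none of E is in solution
- no earlier run changes the charge of J; that part of a forecast is a guess

- amount of D at 5.0 d, in percent of the E charged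
- the change that raises the amount of D at 5.0 d, in percent of the E charged most ("none" if none brings more than 2 percentage points) (spring / summer / midnight / none)
- amount of D at 5.0 d, in percent of the E charged, after spring

- spring: doubling the amount of J, all else as stated
- summer: doubling the dissolution coefficient of E, all else as stated
- midnight: doubling the solubility of E, all else as stated

In the violet run, E that is lost but not yet found as D is dissolved monomer. That gap grows from 20.5% at 8.00 h to 25.3% at 12.0 h, while D gains 6.1 percentage points, a difference carrying the scatter of 0.5 points in each reading. The mean gap divided by D gained per hour reads 15.0 h in violet. No earlier run changes J, so I guess that this time grows as J shrinks, and for this flask the lifetime of dissolved monomer, the time the gap needs to turn into D at its present rate, is 30.0 h.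

Before it can turn into D, E has to dissolve. Violet's E fell to 53.4% by 12.0 h, which reads as a lifetime of 19.1 h, and I treat that as a wait. So 5.0 d less that wait holds 3.36 lifetimes, and I expect 3.48% still dissolved and 96.5% as D. On the same guess spring brings the lifetime back to 15.0 h and D to 99.9%, a gain of 3.4 points. That is more than the 0.95 points I reckon for summer or midnight, taking each as halving the wait. The margin is 2 points, so change J.

The forecast names the same change as I do but lower amounts, 41%, and 78% after spring, holding that “polymerisation looks saturated in monomer and limited by the initiator”.

The flask gives 96.0% of D and 99.9% after spring; spring gains 3.9 points, summer 0.96 points, midnight 1.8 points.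

    L + Q → D + Q, rate k1*[Q]*[L] (k = 0.120 /M/min)
    E ⇌ L, rate k2*(cs2 - [L]) while solid is left; crystals form when [L] > cs2 (solubility = 46.0 mM, k = 0.00190 /min)
    L + J → Q + D (k = 1.20 /M/min)

In this flask half of the turnover of the dissolving up to 5.0 d was done by 0.650 d, half of that of the making of D from L by the later 1.81 d, and L stood at 29.5% at 2.50 d, with E at 0%. With c_Q steady at 0.00460 M, a pseudo-first-order loss, L then fell to 4.05% at 5.00 d, a lifetime of 30.2 h against my 30.0 h. For the neighbour with 1.2 mol% of J the lifetime scales to 125 h, which makes 0.806 lifetimes and a reckoned D of 55.3%; the computed D of that neighbour is lower, 42.5%, with 57% of the charged E still there, solid or dissolved.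

The earlier runs and the new flask were generated by integration for substances that don't exist; scatter was added.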